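**Strategy.** The oxepine ring is cut at two bonds at once, C3–CH2 and CH–O2', which releases its CH2–CH–C(CH3)2 unit as intact isoprene. The key step exploits the rigid five-atom array C3=C2–C1'=C2'–O that runs from chromone ring C into ring B. In a 3-iodo-2'-hydroxyflavone this array carries an electrophilic and a nucleophilic end. A palladium(0)-catalysed, ligand-controlled Heck/allylic-etherification (5+2) annulation with isoprene forms both bonds, closes the seven-membered ring and sets the only stereocentre in one operation. Cobalt-catalysed hydroperoxidation of the remaining isopropenyl group finishes the target. The precursor is an unprotected, fully substituted tricyclic iodoflavone, built by chalcone chemistry and two site-selective iodinations.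

Key step: step 7

Assumption (remark on the chemistry): the (E)-alkenylboronic ester is taken as a catalogue compound (otherwise one hydroboration of 3-methylbut-1-yne with pinacolborane), and the ligand antipode that gives the (S)-product in the annulation is fixed by a pilot run, both antipodes being accessible.

Step 1
Reactants: 1 1-(2,6-dihydroxy-4-methoxyphenyl)ethan-1-one; 2 2,4-bis(benzyloxy)benzaldehyde
Product: 3 (E)-3-[2,4-bis(benzyloxy)phenyl]-1-(2,6-dihydroxy-4-methoxyphenyl)prop-2-en-1-one
Conditions: KOH (50% aq), EtOH, rt, 48–72 h; then 1 M HCl to pH 5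
Reagents that add atoms: none
Why: Claisen–Schmidt condensation, in which E1cB dehydration under equilibrating conditions gives the (E)-enone, benzyl ethers are inert to hydroxide and the C2-symmetric ketone 1 makes the later pyranone closure regiochemically unambiguous.

Step 2
Reactants: 3 chalcone
Product: 5 2-[2,4-bis(benzyloxy)phenyl]-5-hydroxy-7-methoxy-4H-chromen-4-one, via flavanone 4 (not isolated)
Conditions: I2 (10 mol%), DMSO, 125 °C
Reagents that add atoms: none
Why: Iodine/DMSO oxidative cyclisation of a 2'-hydroxychalcone: oxa-Michael closure to 4, α-iodination and loss of HI give the flavone while DMSO re-oxidises iodide, and the hydroxyl not used becomes the chelated 5-OH.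

Step 3
Reactants: 5 flavone
Product: 6 2-[2,4-bis(benzyloxy)phenyl]-5-hydroxy-6-iodo-7-methoxy-4H-chromen-4-one
Conditions: BnMe3N·ICl2 (1.05 equiv), CaCO3, CH2Cl2/MeOH, rt
Reagents that add atoms: benzyltrimethylammonium dichloroiodate C[N+](C)(C)Cc1ccccc1.Cl[I-]Cl
Why: Electrophilic aromatic iodination, in which the phloroglucinol-type ring A outruns the resorcinol diether ring B and a free, chelated 5-OH is known to steer dichloroiodate reagents on 5-hydroxy-7-alkoxyflavones to the ortho position C6 rather than to C8.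

Step 4
Reactants: 6 6-iodoflavone; 7 (E)-4,4,5,5-tetramethyl-2-(3-methylbut-1-en-1-yl)-1,3,2-dioxaborolane
Product: 8 2-[2,4-bis(benzyloxy)phenyl]-5-hydroxy-7-methoxy-6-[(E)-3-methylbut-1-enyl]-4H-chromen-4-one
Conditions: Pd(OAc)2 (5 mol%), SPhos (10 mol%), K2CO3, dioxane/H2O, 80 °C
Reagents that add atoms: none
Why: Suzuki–Miyaura coupling with retention of the (E)-alkenylboronate geometry, a bulky biarylphosphine being chosen for the doubly ortho-substituted electron-rich aryl iodide.

Step 5
Reactants: 8 6-alkenylflavone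
Product: 10 2-[2,4-bis(benzyloxy)phenyl]-5-hydroxy-3-iodo-7-methoxy-6-[(E)-3-methylbut-1-enyl]-4H-chromen-4-one, via C3-lithiated lithium phenoxide 9 (not isolated)
Conditions: LDA (3 equiv), THF, −78 °C; ICH2CH2I (3 equiv), −78 to −30 °C; 1 M HCl quench
Reagents that add atoms: 1,2-diiodoethane ICCI; lithium diisopropylamide [Li+].CC(C)[N-]C(C)C (lithium stays only in 9)
Why: Known C3-lithiation of flavones with LDA (the first equivalent is consumed by the 5-OH) followed by iodine transfer from 1,2-diiodoethane, an iodine source that reacts with the vinyl-lithium but leaves the phenoxide, the styrene and the electron-rich arenes untouched.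

Step 6
Reactants: 10 3-iodoflavone dibenzyl ether
Product: 11 2-(2,4-dihydroxyphenyl)-5-hydroxy-3-iodo-7-methoxy-6-[(E)-3-methylbut-1-enyl]-4H-chromen-4-one
Conditions: BCl3 (5 equiv), C6HMe5 (8 equiv), CH2Cl2, −78 °C; H2O quench
Reagents that add atoms: none
Why: Lewis-acid debenzylation of aryl benzyl ethers with BCl3 and pentamethylbenzene as non-basic cation scavenger, mild enough at −78 °C to spare the 7-OMe group, the vinyl iodide and the styrene.

Step 7
Reactants: 11 3-iodo-2'-hydroxyflavone triol; 12 isoprene (2-methylbuta-1,3-diene)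
Product: 13 (S)-isopropenyl dihydrooxepinoflavone (bridge 2'-O–CH(isopropenyl)–CH2–C3; 5-OH and 4'-OH free; 7-OMe; 6-[(E)-3-methylbut-1-enyl])
Conditions: Pd2(dba)3·CHCl3 (5 mol%), chiral sulfinamide–monophosphine ligand (TY-Phos type, 12 mol%), K2CO3 (3 equiv), isoprene (10 equiv), degassed 1,4-dioxane (0.02 M), 60 °C, sealed tube
Reagents that add atoms: none
Why: Proposed new method: oxidative addition of Pd(0) into the C3–I bond, migratory insertion of the less substituted C=C of isoprene (C3 bonds to its CH2 terminus) and capture of the resulting 2-methyl-η3-allylpalladium at its internal CH terminus by the 2'-phenoxide give 13 and return Pd(0). The closest known reaction type is the Larock heteroannulation of 1,3-dienes by o-halophenols and its enantioselective Heck/Tsuji–Trost form, which turns isoprene into 2-isopropenyl-2,3-dihydrobenzofurans, together with Pd-catalysed (5+2) annulations of dienes on biaryl amines; the extension here is to a vinylogous halide/phenol pair and a seven-membered ether. The oxepine closes in a 7-exo mode (oxygen attacks the allyl carbon next to the new CH2 and the other two allyl carbons stay outside as the isopropenyl group), whereas attack at the far CH2 would need a nine-membered ring. The stereocentre is controlled by the chiral ligand, because the two diastereomeric allyl complexes interconvert by π–σ–π through the unsubstituted CH2 terminus and the ligand pocket decides which allyl face meets the phenoxide. The step needs insertion at the vinyl and not the isopropenyl end of isoprene (secured by the crowded C3–Pd flanked by C4=O and ring B), ring closure ahead of β-hydride elimination and of direct C3–O coupling (excess diene and the rigid array that holds the phenoxide over the allyl), and silence of the other phenols (5-OH is chelated to C4=O and geometrically blocked, 4'-O cannot reach the allyl within the molecule and is held back by dilution). The hindered internal styrene should not insert.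

Step 8
Reactants: 13 (S)-isopropenyl dihydrooxepinoflavone
Product: 15 target hydroperoxide CNP0171472.1 (S), via triethylsilyl peroxide 14 (not isolated)
Conditions: Co(thd)2 (10 mol%), Et3SiH (2 equiv), O2 (1 atm), 1,2-dichloroethane, rt; then MeOH, HCl (cat.), 0 °C
Reagents that add atoms: dioxygen O=O; triethylsilane CC[SiH](CC)CC (silyl group stays only in 14)
Why: Mukaiyama–Isayama hydroperoxysilylation: hydrogen-atom transfer from a cobalt hydride to the unhindered terminal CH2 of the 1,1-disubstituted alkene gives the tertiary radical, O2 capture and Co–OOR/silane exchange give 14, acid methanolysis frees the hydroperoxide, the stereocentre is not touched, and the internal styrene (β-isopropyl, two ortho substituents) should accept hydrogen much more slowly.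

**Compound list**

1 | 1-(2,6-dihydroxy-4-methoxyphenyl)ethan-1-one | COc1cc(O)c(C(C)=O)c(O)c1 | starting material
2 | 2,4-bis(benzyloxy)benzaldehyde | O=Cc1ccc(OCc2ccccc2)cc1OCc1ccccc1 | starting material
3 | (E)-3-[2,4-bis(benzyloxy)phenyl]-1-(2,6-dihydroxy-4-methoxyphenyl)prop-2-en-1-one | COc1cc(O)c(C(=O)/C=C/c2ccc(OCc3ccccc3)cc2OCc2ccccc2)c(O)c1 | intermediate
4 | 2-[2,4-bis(benzyloxy)phenyl]-5-hydroxy-7-methoxychroman-4-one (racemic, in flask) | COc1cc(O)c2c(c1)OC(CC2=O)c1ccc(OCc3ccccc3)cc1OCc1ccccc1 | intermediate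
5 | 2-[2,4-bis(benzyloxy)phenyl]-5-hydroxy-7-methoxy-4H-chromen-4-one | COc1cc(O)c2c(=O)cc(-c3ccc(OCc4ccccc4)cc3OCc3ccccc3)oc2c1 | intermediate
6 | 2-[2,4-bis(benzyloxy)phenyl]-5-hydroxy-6-iodo-7-methoxy-4H-chromen-4-one | COc1cc2oc(-c3ccc(OCc4ccccc4)cc3OCc3ccccc3)cc(=O)c2c(O)c1I | intermediate
7 | (E)-4,4,5,5-tetramethyl-2-(3-methylbut-1-en-1-yl)-1,3,2-dioxaborolane | CC(C)/C=C/B1OC(C)(C)C(C)(C)O1 | starting material
8 | 2-[2,4-bis(benzyloxy)phenyl]-5-hydroxy-7-methoxy-6-[(E)-3-methylbut-1-enyl]-4H-chromen-4-one | COc1cc2oc(-c3ccc(OCc4ccccc4)cc3OCc3ccccc3)cc(=O)c2c(O)c1/C=C/C(C)C | intermediate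
9 | C3-lithiated lithium 5-phenoxide of 8 (in flask) | COc1cc2oc(-c3ccc(OCc4ccccc4)cc3OCc3ccccc3)c([Li])c(=O)c2c(O[Li])c1/C=C/C(C)C | intermediate
10 | 2-[2,4-bis(benzyloxy)phenyl]-5-hydroxy-3-iodo-7-methoxy-6-[(E)-3-methylbut-1-enyl]-4H-chromen-4-one | COc1cc2oc(-c3ccc(OCc4ccccc4)cc3OCc3ccccc3)c(I)c(=O)c2c(O)c1/C=C/C(C)C | intermediate
11 | 2-(2,4-dihydroxyphenyl)-5-hydroxy-3-iodo-7-methoxy-6-[(E)-3-methylbut-1-enyl]-4H-chromen-4-one | COc1cc2oc(-c3ccc(O)cc3O)c(I)c(=O)c2c(O)c1/C=C/C(C)C | intermediate
12 | isoprene | C=CC(C)=C | starting material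
13 | (S)-isopropenyl dihydrooxepinoflavone (2'-O–CH(isopropenyl)–CH2–C3 bridge) | COc1cc2oc3c(c(=O)c2c(O)c1/C=C/C(C)C)C[C@@H](C(C)=C)Oc1cc(O)ccc1-3 | intermediate
14 | (S)-triethylsilyl peroxide of the target (in flask) | COc1cc2oc3c(c(=O)c2c(O)c1/C=C/C(C)C)C[C@@H](C(C)(C)OO[Si](CC)(CC)CC)Oc1cc(O)ccc1-3 | intermediate
15 | CNP0171472.1, (S)-2-hydroperoxypropan-2-yl dihydrooxepinoflavone | COc1cc2oc3c(c(=O)c2c(O)c1/C=C/C(C)C)C[C@@H](C(C)(C)OO)Oc1cc(O)ccc1-3 | target

Total step count: 8. Longest linear sequence: 8 steps (from 1 or 2 to 15).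

**Steps most likely to fail**

**Step 7 (labelled key step).**
- What may go wrong:
  - The seven-membered C–O closure may be slow enough for β-hydride elimination to a diene to take over.
  - The 4'-phenoxide may be allylated between molecules.
  - Enantio-induction may be poor or may erode through reversible ionisation of the allyl aryl ether.
- The fallback uses known chemistry only, sets out from 11 and comes back at 13.
  - Stille coupling of 11 with commercial tributyl(3-methylbut-2-enyl)stannane gives artocarpin F1.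
  - TBSCl/imidazole silylates the two ring-B phenols, the chelated 5-OH staying free, to give 2',4'-bis-O-TBS-artocarpin F2.
  - Shi epoxidation (D-fructose-derived ketone, limiting Oxone) of the unhindered trisubstituted prenyl alkene gives the (R)-epoxide F3.
  - TBAF frees the 2'-phenoxide, which opens the epoxide at its CH carbon (7-exo-tet, inversion) to the (S)-tertiary alcohol F4.
  - Dehydration with SOCl2/pyridine towards a methyl group gives 13.

**Step 8.**
- What may go wrong:
  - Hydrogen-atom transfer to the styrene may compete.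
  - The cobalt may be sequestered by the 5-hydroxy-4-keto chelate.
- The fallback postpones the styrene until after the peroxidation, sets out from 6 and comes back at 14.
  - C3-lithiation/iodination of 6 as in step 5 gives the 3,6-diiodide F5.
  - BCl3/pentamethylbenzene gives the diiodo triol F6.
  - The isoprene annulation of step 7 at the more reactive α-iodoenone C3–I gives the (S)-6-iodo isopropenyl oxepinoflavone F7.
  - Co(thd)2/Et3SiH/O2, now facing a single alkene, gives the (S)-6-iodo triethylsilyl peroxide F8.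
  - Hydrostannation of 3-methylbut-1-yne with Bu3SnH supplies (E)-tributyl(3-methylbut-1-enyl)stannane F9.
  - A neutral Stille coupling of F8 with F9 (Pd2(dba)3, AsPh3, 25–40 °C), a coupling type that dialkyl and silyl peroxides tolerate, gives 14.

**Step 3.**
- What may go wrong: iodination may occur at C8 or on ring B instead of at C6.
- The fallback fixes the C6 substituent through a symmetric phenol instead of a directed substitution, sets out from 2 and comes back at 8.
  - Catalogue 4-bromo-3,5-dimethoxyphenol is C-acetylated ortho to the hydroxyl (Ac2O, BF3·OEt2, Fries conditions; both ortho positions are equivalent) to 1-(3-bromo-6-hydroxy-2,4-dimethoxyphenyl)ethanone F10.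
  - Claisen–Schmidt condensation with 2 gives the bromochalcone F11.
  - I2/DMSO gives the 6-bromo-5,7-dimethoxyflavone F12.
  - Suzuki–Miyaura coupling with 7 gives the 6-alkenyl-5,7-dimethoxyflavone F13.
  - Chelation-controlled cleavage of the 5-OMe group with MgI2 etherate, which leaves the benzyl ethers in place, gives 8.

**Further compounds**

F1 | step 7 | artocarpin | COc1cc2oc(-c3ccc(O)cc3O)c(CC=C(C)C)c(=O)c2c(O)c1/C=C/C(C)C
F2 | step 7 | 2',4'-bis-O-(tert-butyldimethylsilyl)artocarpin | COc1cc2oc(-c3ccc(O[Si](C)(C)C(C)(C)C)cc3O[Si](C)(C)C(C)(C)C)c(CC=C(C)C)c(=O)c2c(O)c1/C=C/C(C)C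
F3 | step 7 | (R)-epoxide of F2 (3-[(3,3-dimethyloxiran-2-yl)methyl]flavone) | COc1cc2oc(-c3ccc(O[Si](C)(C)C(C)(C)C)cc3O[Si](C)(C)C(C)(C)C)c(C[C@H]3OC3(C)C)c(=O)c2c(O)c1/C=C/C(C)C
F4 | step 7 | (S)-2-hydroxypropan-2-yl dihydrooxepinoflavone | COc1cc2oc3c(c(=O)c2c(O)c1/C=C/C(C)C)C[C@@H](C(C)(C)O)Oc1cc(O)ccc1-3
F5 | step 8 | 2-[2,4-bis(benzyloxy)phenyl]-5-hydroxy-3,6-diiodo-7-methoxy-4H-chromen-4-one | COc1cc2oc(-c3ccc(OCc4ccccc4)cc3OCc3ccccc3)c(I)c(=O)c2c(O)c1I
F6 | step 8 | 2-(2,4-dihydroxyphenyl)-5-hydroxy-3,6-diiodo-7-methoxy-4H-chromen-4-one | COc1cc2oc(-c3ccc(O)cc3O)c(I)c(=O)c2c(O)c1I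
F7 | step 8 | (S)-6-iodo isopropenyl dihydrooxepinoflavone | COc1cc2oc3c(c(=O)c2c(O)c1I)C[C@@H](C(C)=C)Oc1cc(O)ccc1-3
F8 | step 8 | (S)-6-iodo triethylsilyl peroxide | COc1cc2oc3c(c(=O)c2c(O)c1I)C[C@@H](C(C)(C)OO[Si](CC)(CC)CC)Oc1cc(O)ccc1-3
F9 | step 8 | (E)-tributyl(3-methylbut-1-enyl)stannane | CCCC[Sn](CCCC)(CCCC)/C=C/C(C)C
F10 | step 3 | 1-(3-bromo-6-hydroxy-2,4-dimethoxyphenyl)ethan-1-one | COc1cc(O)c(C(C)=O)c(OC)c1Br
F11 | step 3 | (E)-3-[2,4-bis(benzyloxy)phenyl]-1-(3-bromo-6-hydroxy-2,4-dimethoxyphenyl)prop-2-en-1-one | COc1cc(O)c(C(=O)/C=C/c2ccc(OCc3ccccc3)cc2OCc2ccccc2)c(OC)c1Br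
F12 | step 3 | 2-[2,4-bis(benzyloxy)phenyl]-6-bromo-5,7-dimethoxy-4H-chromen-4-one | COc1cc2oc(-c3ccc(OCc4ccccc4)cc3OCc3ccccc3)cc(=O)c2c(OC)c1Br
F13 | step 3 | 2-[2,4-bis(benzyloxy)phenyl]-5,7-dimethoxy-6-[(E)-3-methylbut-1-enyl]-4H-chromen-4-one | COc1cc2oc(-c3ccc(OCc4ccccc4)cc3OCc3ccccc3)cc(=O)c2c(OC)c1/C=C/C(C)C
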